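**Assumption:** 4-methoxy-2-methylphenol, isoprene and (E)-geranylacetone are bought. The enantiomer of the chiral acid used in step 2 that gives the (S)-cycloadduct is identified in a first screen (both antipodes of the catalyst are accessible).

## Retrosynthetic overview

1. Target 15 ⇐ δ-tocotrienol 13 by C5-selective ortho-formylation (last step).
2. 13 ⇐ (S)-2-vinylchromane 5 + C14 (E,E)-vinyl iodide 10, joined at C2'–C3' by hydroboration/B-alkyl Suzuki coupling, then O-demethylation.
3. Chromane ring (the only ring formed; the arene is bought) ⇐ dearomatised o-quinone methide 4 + isoprene in a catalytic enantioselective oxa-[4+2] that closes the pyran ring and sets C2 in one step.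
4. o-Quinone methide precursor 2 ⇐ 4-methoxy-2-methylphenol + CH2O; vinyl iodide 10 ⇐ geranylacetone via terminal alkyne and carboalumination/iodination.

## Route

Step 1
Reactants: 1 4-methoxy-2-methylphenol
Product: 2 2-(hydroxymethyl)-4-methoxy-6-methylphenol
Conditions: 37% aq. CH2O (3 equiv), NaOH (1.05 equiv), H2O, 0 °C → rt, 48 h; AcOH to pH 6
Reagents that add atoms: formaldehyde, C=O
Why: Lederer–Manasse hydroxymethylation, in which the phenoxide attacks formaldehyde at the only free ortho position (the other ortho carbon carries CH3 and the para carbon carries OMe).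

Step 2
Reactants: 2 2-(hydroxymethyl)-4-methoxy-6-methylphenol; 3 isoprene
Product: 5 (S)-6-methoxy-2,8-dimethyl-2-vinylchromane, via o-quinone methide 4 (not isolated)
Conditions: 2 added over 6 h to isoprene (10 equiv), chiral BINOL-derived N-triflyl imidodiphosphorimidate (IDPi) Brønsted acid (3 mol %), 5 Å MS, CHCl3/cyclohexane, −20 → 0 °C, sealed vessel; Et3N quench
Reagents that add atoms: none
Why: Proposed new method: the confined chiral acid dehydrates 2 to the O-protonated o-quinone methide, held as a hydrogen-bonded ion pair, and the methyl-substituted double bond of isoprene adds to it in an asynchronous inverse-demand oxa-Diels–Alder reaction (exocyclic CH2 to the diene CH2 terminus, then the catalyst-bound oxygen closes on the tertiary allyl-cation carbon), so rearomatisation drives the step, Markovnikov polarisation gives the 2-methyl-2-vinyl regioisomer, and the chiral anion at the bond-forming oxygen selects the diene face to give (S) at C2; the closest known reaction types are chiral phosphoric-acid-catalysed [4+2] cycloadditions of in-situ o-quinone methides with styrenes and IDPi-catalysed cycloadditions of isoprene.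

Step 3
Reactants: 6 (E)-geranylacetone
Product: 8 (5E)-6,10-dimethylundeca-5,9-dien-1-yne, via enol phosphate 7 (not isolated)
Conditions: LDA (1.05 equiv), THF, −78 °C; ClP(O)(OEt)2 (1.1 equiv), −78 °C → rt; then LDA (2.3 equiv), THF, −78 °C → rt; H2O
Reagents that add atoms: none
Why: Negishi methyl-ketone-to-alkyne conversion, in which the kinetic enolate on the CH3 side is trapped as the enol phosphate and then undergoes LDA-induced β-elimination, leaving the E-trisubstituted alkene untouched.

Step 4
Reactants: 8 (5E)-6,10-dimethylundeca-5,9-dien-1-yne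
Product: 10 (1E,5E)-1-iodo-2,6,10-trimethylundeca-1,5,9-triene, via alkenylalane 9 (not isolated)
Conditions: AlMe3 (2.0 equiv), Cp2ZrCl2 (0.25 equiv), CH2Cl2, 0 °C → rt, 12 h; then I2 (1.3 equiv), THF, −30 → 0 °C
Reagents that add atoms: trimethylaluminium, C[Al](C)C; iodine, II
Why: Negishi Zr-catalysed carboalumination adds Me–Al syn across the terminal alkyne (Me to the internal carbon) and iodinolysis proceeds with retention, fixing the E geometry of the future C3'=C4' bond; the trisubstituted alkenes do not react.

Step 5
Reactants: 5 (S)-6-methoxy-2,8-dimethyl-2-vinylchromane; 10 (1E,5E)-1-iodo-2,6,10-trimethylundeca-1,5,9-triene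
Product: 12 (R)-δ-tocotrienol methyl ether [(2R)-6-methoxy-2,8-dimethyl-2-[(3E,7E)-4,8,12-trimethyltrideca-3,7,11-trien-1-yl]chromane], via B-alkyl-9-BBN adduct 11 (not isolated)
Conditions: 9-BBN-H (1.15 equiv), THF, 0 °C → rt, 6 h; then 10 (1.05 equiv), PdCl2(dppf) (5 mol %), 3 M aq. NaOH (3 equiv), THF, 55 °C, degassed
Reagents that add atoms: none
Why: Anti-Markovnikov hydroboration of the only terminal alkene followed by B-alkyl Suzuki–Miyaura coupling, which retains the vinyl iodide geometry and does not touch C2 (the descriptor changes from S to R only because the CIP ranking of the substituents changes).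

Step 6
Reactants: 12 (R)-δ-tocotrienol methyl ether
Product: 13 (R)-δ-tocotrienol [(2R)-2,8-dimethyl-2-[(3E,7E)-4,8,12-trimethyltrideca-3,7,11-trien-1-yl]chroman-6-ol]
Conditions: EtSNa (6 equiv), DMF, 130 °C, 4 h, Ar; 1 M HCl work-up
Reagents that add atoms: none
Why: SN2 O-demethylation by thiolate, which attacks only the methyl carbon (the tertiary O1–C2 ether cannot undergo SN2) and is inert towards the isolated trisubstituted alkenes.

Step 7
Reactants: 13 (R)-δ-tocotrienol
Product: 15 (R)-5-formyl-δ-tocotrienol [(2R)-6-hydroxy-2,8-dimethyl-2-[(3E,7E)-4,8,12-trimethyltrideca-3,7,11-trien-1-yl]chromane-5-carbaldehyde], via 5-hydroxymethyl phenol 14 (not isolated)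
Conditions: MgCl2 (2.0 equiv), Et3N (4.0 equiv), (CH2O)n (6 equiv), THF, reflux, 4 h, Ar; 1 M HCl
Reagents that add atoms: formaldehyde (from paraformaldehyde), C=O
Why: Casnati–Skattebøl magnesium-mediated ortho-formylation, in which the magnesium phenoxide delivers CH2O to an ortho carbon and a second CH2O oxidises the benzylic alkoxide by hydride transfer; C5 is expected to be favoured over C7 because the ortho position next to the fused ring is the more reactive one in δ-tocols (ring-fusion bond fixation), and this regioselectivity is an expectation rather than a certainty.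

## Compound list

1 | 4-methoxy-2-methylphenol | COc1ccc(O)c(C)c1 | starting material
2 | 2-(hydroxymethyl)-4-methoxy-6-methylphenol | COc1cc(C)c(O)c(CO)c1 | intermediate
3 | isoprene (2-methylbuta-1,3-diene) | C=CC(C)=C | starting material
4 | 4-methoxy-2-methyl-6-methylidenecyclohexa-2,4-dien-1-one (o-quinone methide, present as its O-protonated ion pair) | O=C1C(=C)C=C(OC)C=C1C | intermediate (not isolated)
5 | (S)-6-methoxy-2,8-dimethyl-2-vinylchromane | C=C[C@]1(C)CCc2cc(OC)cc(C)c2O1 | intermediate
6 | (E)-geranylacetone [(5E)-6,10-dimethylundeca-5,9-dien-2-one] | CC(C)=CCC/C(C)=C/CCC(C)=O | starting material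
7 | diethyl (5E)-6,10-dimethylundeca-1,5,9-trien-2-yl phosphate | CC(C)=CCC/C(C)=C/CCC(=C)OP(=O)(OCC)OCC | intermediate (not isolated)
8 | (5E)-6,10-dimethylundeca-5,9-dien-1-yne | CC(C)=CCC/C(C)=C/CCC#C | intermediate
9 | dimethyl[(1E,5E)-2,6,10-trimethylundeca-1,5,9-trien-1-yl]alane | CC(C)=CCC/C(C)=C/CC/C(C)=C/[Al](C)C | intermediate (not isolated)
10 | (1E,5E)-1-iodo-2,6,10-trimethylundeca-1,5,9-triene | CC(C)=CCC/C(C)=C/CC/C(C)=C/I | intermediate
11 | 9-{2-[(2R)-6-methoxy-2,8-dimethylchroman-2-yl]ethyl}-9-borabicyclo[3.3.1]nonane | B1(CC[C@]2(C)CCc3cc(OC)cc(C)c3O2)C4CCCC1CCC4 | intermediate (not isolated)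
12 | (2R)-6-methoxy-2,8-dimethyl-2-[(3E,7E)-4,8,12-trimethyltrideca-3,7,11-trien-1-yl]chromane | CC(C)=CCC/C(C)=C/CC/C(C)=C/CC[C@]1(C)CCc2cc(OC)cc(C)c2O1 | intermediate
13 | (2R)-2,8-dimethyl-2-[(3E,7E)-4,8,12-trimethyltrideca-3,7,11-trien-1-yl]chroman-6-ol (δ-tocotrienol) | CC(C)=CCC/C(C)=C/CC/C(C)=C/CC[C@]1(C)CCc2cc(O)cc(C)c2O1 | intermediate
14 | (2R)-5-(hydroxymethyl)-2,8-dimethyl-2-[(3E,7E)-4,8,12-trimethyltrideca-3,7,11-trien-1-yl]chroman-6-ol (present as its magnesium phenoxide) | CC(C)=CCC/C(C)=C/CC/C(C)=C/CC[C@]1(C)CCc2c(CO)c(O)cc(C)c2O1 | intermediate (not isolated)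
15 | (2R)-6-hydroxy-2,8-dimethyl-2-[(3E,7E)-4,8,12-trimethyltrideca-3,7,11-trien-1-yl]chromane-5-carbaldehyde | CC(C)=CCC/C(C)=C/CC/C(C)=C/CC[C@]1(C)CCc2c(C=O)c(O)cc(C)c2O1 | target

## Totals and risks

Total step count: 7. Longest linear sequence: 5 (steps 1, 2, 5, 6, 7; the branch through steps 3, 4, 5, 6, 7 is equally long).

**Step 2 (enantioselective o-quinone methide/isoprene cycloaddition).** The risks are low ee, self-condensation of the quinone methide, and acid ionisation of the tertiary allylic ether in the product, which would erode ee. The fallback gives up catalyst control. It sets out from 2, which is heated with excess isoprene and no acid (toluene, 160 °C, sealed tube) to give racemic 6-methoxy-2,8-dimethyl-2-vinylchromane F1. F1 is resolved by preparative chiral SFC; the (S)-enantiomer is compound 5, where the route is rejoined, and the (R)-6-methoxy-2,8-dimethyl-2-vinylchromane F2 is discarded.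

**Step 7 (formylation).** The risks are C5/C7 regioselectivity, 5,7-diformylation and incomplete conversion of the hindered phenol. The fallback installs the carbon at the alcohol oxidation level through a covalent template and oxidises separately. It sets out from 13, which is condensed with PhB(OH)2 and paraformaldehyde (cat. EtCO2H, toluene, Dean–Stark) to the cyclic phenylboronate of the 5-hydroxymethyl phenol F6. F6 is stable to chromatography, so any C7 isomer is removed here. Transesterification with propane-1,3-diol releases 14, this time isolated, and activated MnO2 in CH2Cl2 oxidises the o-hydroxybenzyl alcohol to 15, where the route is rejoined.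

**Step 5 (one-pot hydroboration/B-alkyl Suzuki).** The risks are sluggish transmetalation of the borane next to the quaternary centre and protodeboronation. The fallback replaces the in-situ borane by an isolated iodide and an organozinc. It sets out from 5, which is hydroborated (9-BBN, giving 11) and oxidised (NaOH/H2O2) to (S)-2-(6-methoxy-2,8-dimethylchroman-2-yl)ethan-1-ol F3. I2/PPh3/imidazole converts this to (S)-2-(2-iodoethyl)-6-methoxy-2,8-dimethylchromane F4. Zinc dust/LiCl in THF gives the alkylzinc iodide F5, which is Negishi-coupled with 10 (Pd(PPh3)4, THF, 40 °C) to give 12, where the route is rejoined.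

## Further compounds

F1 | step 2 | racemic 6-methoxy-2,8-dimethyl-2-vinylchromane | C=CC1(C)CCc2cc(OC)cc(C)c2O1
F2 | step 2 | (R)-6-methoxy-2,8-dimethyl-2-vinylchromane | C=C[C@@]1(C)CCc2cc(OC)cc(C)c2O1
F3 | step 5 | (S)-2-(6-methoxy-2,8-dimethylchroman-2-yl)ethan-1-ol | OCC[C@]1(C)CCc2cc(OC)cc(C)c2O1
F4 | step 5 | (S)-2-(2-iodoethyl)-6-methoxy-2,8-dimethylchromane | ICC[C@]1(C)CCc2cc(OC)cc(C)c2O1
F5 | step 5 | {2-[(2S)-6-methoxy-2,8-dimethylchroman-2-yl]ethyl}zinc iodide | I[Zn]CC[C@]1(C)CCc2cc(OC)cc(C)c2O1
F6 | step 7 | cyclic phenylboronate (2-phenyl-4H-1,3,2-dioxaborin fused at C5/C6) of (2R)-5-(hydroxymethyl)-δ-tocotrienol | CC(C)=CCC/C(C)=C/CC/C(C)=C/CC[C@]1(C)CCc2c3COB(c4ccccc4)Oc3cc(C)c2O1
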